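**The product wanted.** The target was the product I wanted from this flask, and the uncatalysed product took substrate from it by a second road.

| flask | substrate | coupling partner | free catalyst | second catalyst | remark | time |
|---|---|---|---|---|---|---|
| north-east | 2.0 × 10⁻⁴ M | 0.50 mM | 0.15 µM | 0.40 µM | the very flask that is asked about, followed so far |  |
| west | 2.0 × 10⁻⁴ M | 0.50 mM | 0.15 µM | 0.60 µM | run made earlier |  |
| flask | 2.0 × 10⁻⁴ M | 0.500 mM | 0.15 µM | 0.40 µM |  | 5.0 min |

north-east run (percent of the substrate charged)

| time / s | uncatalysed product / % | target / % |
|---|---|---|
| 10.0 | 6 | 60 |
| 20.0 | 8 | 79 |
| 30.0 | 3 | 83 |
| 60.0 | 7 | 94 |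
| 120 | 9 | 97 |

west run (percent of the substrate charged)

| time / min | uncatalysed product / % | target / % |
|---|---|---|
| 0.417 | 1 | 93 |
| 0.833 | 5 | 96 |
| 1.33 | 6 | 97 |
| 2.50 | 5 | 91 |
| 5.00 | 6 | 93 |

(each reading ± 2 percentage points)

- share of uncatalysed product in uncatalysed product plus target at 0.080 s
- share of uncatalysed product in uncatalysed product plus target at 4.0 s
- share of uncatalysed product in uncatalysed product plus target at 5.0 min
- which of uncatalysed product and target there is more of at 5.0 min

- the analysis behind the earlier runs scatters by 2 percentage points, standard deviation
- steps that have been proposed: substrate + free catalyst -> free catalyst + intermediate; coupling partner + second catalyst + intermediate -> second catalyst + target; substrate + coupling partner -> uncatalysed product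

**Which numbers count.** I asked first what each number could do to the late share. On the proposed steps, substrate left by two roads, each first order in it, so their rates stood in a ratio proportional to [free catalyst]/[coupling partner]. The substrate charge cancelled from that ratio, while an error in [free catalyst] or [coupling partner] shifted its logarithm by the same amount. The second catalyst acted beyond the branch. Uncatalysed product averaged 6.60% in the north-east run and 4.60% in the west run, a gap within twice its scatter of 1.3 percentage points. I therefore pooled them. The number to know well was this level of uncatalysed product.

**The number.** The pooled mean was 5.60%, with a standard error of 0.63 points. Taking the two products to share the substrate at the end, I used this mean as the share at 5.0 min. From it I reckoned 16.9, the branch ratio, substrate sent towards target per substrate lost to uncatalysed product, a selectivity factor. Its logarithm was 1.23, and a share higher by one standard error lowered that by 0.0494. I expected far more target than uncatalysed product.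

**The forecast.** The forecast gave 92.5%, 15% and 5.6% at the three asked times, with target ahead, reasoning that “the target rises later through the intermediate”.

**The result.** The flask gave 92.2%, 14.9% and 5.50%, with target ahead at 94.5% against 5.50%.

    substrate + free catalyst → free catalyst + intermediate (k = 1.80 × 10⁷ M⁻¹ s⁻¹)
    coupling partner + second catalyst + intermediate → second catalyst + target (k = 6.10 × 10⁸ M⁻² s⁻¹)
    substrate + coupling partner → uncatalysed product (k = 320 M⁻¹ s⁻¹)

**The branch.** At 0.00405 min in this flask, the catalysed road used substrate 17 times as fast as the uncatalysed road, with half-lives of 0.26 s against 4.39 s; at 5.0 min the share in this flask was 5.50%, beside the 5.60% behind the branch ratio of 16.9 from the readings. For a neighbour flask charged with 3.8 × 10⁻⁷ M of free catalyst, its other charges as in this flask, I multiplied the branch ratio by 2.53, adding 0.404 to its logarithm and reaching 42.7, so the reckoned share of 2.29% stood against that neighbour's simulated 2.27%.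

(All runs come from a simulation on assumed constants; the scatter is artificial.)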